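The beta run, charged with 1.8 M of partner, read 62.4% product at 5.00 h and 69.1% at 12.0 h, and the eta run flattened from 35.5% to 36.1% between 10.0 h and 12.0 h. Read these as flasks closing on an equilibrium. In the last beta reading, the fraction of substrate made into product, divided by the fraction left and by the partner left, comes to 1.54 M⁻¹. Call this the closing ratio, the equilibrium constant as far as a reading gives it. The last eta reading gives 1.35 M⁻¹. You carry the beta figure, and it reads low if that flask was still climbing.

| setting | delta | beta | eta | south-east | south | north-west | east | west | south-west |
|---|---|---|---|---|---|---|---|---|---|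
| substrate | 0.50 M | 0.50 M | 0.50 M | 0.50 M | 2.0 M | 0.50 M | 0.50 M | 0.50 M | 0.30 M |
| partner | 0.085 M | 1.8 M | 0.60 M | 0.150 M | 0.600 M | 1.00 M | 2.50 M | 0.600 M | 0.600 M |
| precatalyst | 0.85 mM | 0.85 mM | 0.70 mM | 0.85 mM | 0.20 mM | 3.0 mM | 0.85 mM | 0.85 mM | 0.85 mM |
| remark | run made earlier | run made earlier | run made earlier |  |  |  |  |  |  |
| time |  |  |  | 25 h | 25 h | 25 h | 25 h | 25 h | 25 h |

| delta: time / h | delta: product / % | beta: time / h | beta: product / % | eta: time / h | eta: product / % |
|---|---|---|---|---|---|
| 1.00 | 1.8 | 1.00 | 15.4 | 3.00 | 16.0 |
| 2.50 | 0 | 2.50 | 44.3 | 6.00 | 25.8 |
| 5.00 | 1.4 | 5.00 | 62.4 | 10.0 | 35.5 |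
| 12.0 | 4.0 | 12.0 | 69.1 | 12.0 | 36.1 |

(scatter of a reading: 1 percentage point)

- all flasks from highest to lowest amount of product, in percent of the substrate charged, at 25 h (south-east / south / north-west / east / west / south-west)
- the amount of product, in percent of the substrate charged of the flask you put first, at 25 h
- the amount of product, in percent of the substrate charged of the flask you put last, at 25 h

- what may be going on: partner + precatalyst -> free catalyst + spent reagent; substrate + partner + free catalyst <-> product + free catalyst; free catalyst + product -> spent catalyst

Now keep a ledger of your own for east, where substrate is the limiting reagent, at 0.50 M against 2.50 M of partner. Spent catalyst can hold at most 0.170% of the substrate charged, so you drop that entry. A fraction x goes to product and the rest stays substrate, while the partner left is its charge less x of the substrate charge. The books close where x over the rest equals the closing ratio times that partner, at 76.5%.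

In south-east partner is limiting, at 0.150 M against 0.50 M of substrate, and its charge allows 30.0% of the substrate, yet the books close lower, at 12.1%. The delta run read 4.0% at 12.0 h against a close of 7.08%. South-east has more partner than the delta run and twice the time, so you expect it to arrive.

The same ledger gives 53.0% for north-west, 42.1% for south-west, 38.5% for west and 21.2% for south. South has a quarter of the usual precatalyst and may fall short of its close, but you still place it above south-east.

The forecast commits to the same order, east > north-west > south-west > west > south > south-east, with 76% first and 11.5% last. Its ground: “The plateaus look like equilibrium, not catalyst death.”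

The flasks give east > north-west > south-west > west > south > south-east, with 78.1% in east against your 76.5% and 12.5% in south-east against your 12.1%.

    partner + precatalyst → free catalyst + spent reagent (k = 0.0221 M⁻¹ min⁻¹)
    substrate + partner + free catalyst ⇌ product + free catalyst, rate k2*[substrate]*[partner]*[free catalyst] forward; the back reaction follows from the equilibrium constant (K = 1.70 M⁻¹, k = 3.94 M⁻² min⁻¹)
    free catalyst + product → spent catalyst (k = 0.00188 M⁻¹ min⁻¹)

East at 25.0 h still holds 36.4% of its catalyst as free catalyst, yet its product at 250 h is still 78.0%. Carry the closing ratio to a neighbour, a flask like east with 1.0 M of partner, which is 2.00 equiv of partner to substrate. The ledger closes there at 53.0%. That neighbour ends with 54.9% product, 45.0% substrate and 72% of its partner left.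

(The numbers in the tables are simulated with constants of no real substance.)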